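**Retrosynthetic overview**
- Feature: ring B of the target (O1–C2–C3–C3a–C7a) carries a veratryl group on C2 trans to a one-carbon substituent on C3. This is the pattern of a flavanone (O1–C2–C3–C4–C4a–C8a) that has expelled C4 from the ring, with C4 surviving as the C3 methyl carbon.
- Key disconnection: the C3–C3a bond. It is made by moving ring A carbon C4a from C4 to C3 of an (S)-flavanone with a trivalent iodine oxidant in trimethyl orthoformate, and the extruded C4 appears as a trans methyl ester.
- After it: CO2Me → CH2OH → CH2I → CH3. The C5–C1' bond then comes from Br–Li exchange and Felkin–Anh addition to O-TBDPS (S)-lactaldehyde (C2' from lactate, C1' by 1,2-induction), followed by desilylation.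
- Before it: ring bromination of 2-hydroxy-3-methoxyacetophenone, enaminone formation, acid closure to 6-bromo-8-methoxychromone, and Pd/pyridine-oxazoline asymmetric conjugate arylation to set C2.
- Ring order: ring A and ring C (veratryl) are bought. The pyranone ring is closed in step 3 and contracted to ring B in step 5.

Key step: step 5

Assumption: the sense of induction in step 4 is taken from the cyclic-enone model of the Pd/PyOx system, in which the (S)-ligand would give the (R)-flavanone. The (R)-ligand is therefore specified. If the sense proves opposite, the antipodal ligand is used and nothing else changes.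

Step 1
Reactants: 1 2-hydroxy-3-methoxyacetophenone
Product: 2 1-(5-bromo-2-hydroxy-3-methoxyphenyl)ethan-1-one
Conditions: NBS (1.05 equiv), MeCN, 0 °C to rt
Reagents that add atoms: N-bromosuccinimide, O=C1CCC(=O)N1Br
Why: Electrophilic aromatic bromination should go to C5, the only open position that is para to the free phenol and meta to the acetyl group, as seen with the related o-vanillin system.

Step 2
Reactants: 2 1-(5-bromo-2-hydroxy-3-methoxyphenyl)ethan-1-one; 3 N,N-dimethylformamide dimethyl acetal
Product: 4 (E)-1-(5-bromo-2-hydroxy-3-methoxyphenyl)-3-(dimethylamino)prop-2-en-1-one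
Conditions: 3 (2 equiv), toluene, 100 °C
Reagents that add atoms: none
Why: Condensation of the acidic acetyl methyl group with an amide acetal (enaminone formation) is the standard one-carbon homologation of 2-hydroxyacetophenones towards 2,3-unsubstituted chromones.

Step 3
Reactants: 4 (E)-1-(5-bromo-2-hydroxy-3-methoxyphenyl)-3-(dimethylamino)prop-2-en-1-one
Product: 5 6-bromo-8-methoxy-4H-chromen-4-one
Conditions: conc. HCl, CH2Cl2, 40 °C
Reagents that add atoms: none
Why: Acid-promoted conjugate addition–elimination, in which the phenol oxygen attacks the protonated enaminone β-carbon and dimethylamine leaves, closes the pyranone ring irreversibly because the chromone is aromatic.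

Step 4
Reactants: 5 6-bromo-8-methoxy-4H-chromen-4-one; 6 3,4-dimethoxyphenylboronic acid
Product: 7 (2S)-6-bromo-2-(3,4-dimethoxyphenyl)-8-methoxychroman-4-one
Conditions: Pd(OCOCF3)2 (5 mol %), (R)-t-BuPyOx [(R)-4-tert-butyl-2-(pyridin-2-yl)-4,5-dihydrooxazole, 6 mol %], NH4PF6 (30 mol %), H2O (5 equiv), 6 (2 equiv), ClCH2CH2Cl, 60 °C, air; recrystallisation to raise enantiopurity if needed
Reagents that add atoms: none
Why: In this palladium-catalysed asymmetric conjugate addition of an arylboronic acid to a chromone, the aryl–palladium species inserts C2=C3 on the face left open by the ligand tert-butyl group to set C2 as S, and the cycle stays at divalent palladium so the C–Br bond is not touched.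

Step 5
Reactants: 7 (2S)-6-bromo-2-(3,4-dimethoxyphenyl)-8-methoxychroman-4-one
Product: 11 methyl (2S,3S)-trans-5-bromo-2-(3,4-dimethoxyphenyl)-7-methoxy-2,3-dihydrobenzofuran-3-carboxylate, via methyl enol ether 8 (not isolated), via trans C3 iodane ketal 9 (not isolated), via dimethoxycarbenium ion 10 (not isolated)
Conditions: PhI(OAc)2 (1.2 equiv), conc. H2SO4 (cat.), HC(OMe)3 (solvent), 0 °C to rt; aq NaHCO3
Reagents that add atoms: trimethyl orthoformate, COC(OC)OC (both ester oxygens and the OCH3 carbon); (diacetoxyiodo)benzene, CC(=O)OI(OC(C)=O)c1ccccc1 (atoms only in intermediate 9)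
Why: Acid and orthoformate should turn ketone 7 into methyl enol ether 8, the electrophilic trivalent iodine reagent then binds C3 on the face away from the pseudo-equatorial C2 veratryl group while methanol caps C4, and the resulting trans iodane ketal 9 holds its equatorial C3–I bond antiperiplanar to the C4–C4a ring bond. Departure of iodobenzene, pushed by the two methoxy groups on C4, lets C4a slide from C4 to C3 to form the C3–C3a bond, and cation 10 hands a methyl group to acetate to leave ester 11. The closest known reaction type is the oxidative 1,2-aryl shift of alkyl aryl ketones to methyl 2-arylalkanoates with PhI(OAc)2 or Tl(NO3)3 in trimethyl orthoformate, which is documented on flavanones as a contraction to trans 2-aryl-2,3-dihydrobenzofuran-3-carboxylates. Ring B is therefore closed not by a cyclisation but by a six-to-five contraction, the ipso carbon C4a attacking C3 from the rear of the C–I bond through a phenonium-like bridged transition state. The new C3 stereocentre is controlled by C2, since anti iodination followed by inversion puts the ester carbon trans to the aryl group (2S,3S), which is also the more stable arrangement, while C2 itself is not a reacting centre. The step needs migration of C4a in preference to the electron-rich C2 aryl group, to proton loss towards the flavone and to retro-oxa-Michael opening; the ketal secures this because it supplies the push at C4, its axial methoxy group clashes with an axial C2 aryl group and so suppresses the diaxial conformer that aryl migration from C2 requires, O1 ortho to C4a raises the migratory aptitude of ring A, and masking of the carbonyl removes the enolisable ketone through which C2–O1 would open.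

Step 6
Reactants: 11 methyl (2S,3S)-trans-5-bromo-2-(3,4-dimethoxyphenyl)-7-methoxy-2,3-dihydrobenzofuran-3-carboxylate
Product: 12 [(2S,3R)-5-bromo-2-(3,4-dimethoxyphenyl)-7-methoxy-2,3-dihydrobenzofuran-3-yl]methanol (trans; the descriptor changes by priority only)
Conditions: i-Bu2AlH (2.5 equiv), CH2Cl2, −78 to 0 °C; aq potassium sodium tartrate
Reagents that add atoms: none
Why: Hydride reduction of the ester to the primary alcohol with i-Bu2AlH is non-basic and cold, so C3 is not epimerised and the aryl bromide and aryl ethers are inert.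

Step 7
Reactants: 12 [(2S,3R)-5-bromo-2-(3,4-dimethoxyphenyl)-7-methoxy-2,3-dihydrobenzofuran-3-yl]methanol
Product: 13 (2S,3S)-5-bromo-2-(3,4-dimethoxyphenyl)-3-(iodomethyl)-7-methoxy-2,3-dihydrobenzofuran
Conditions: I2, PPh3, imidazole, CH2Cl2, 0 °C to rt
Reagents that add atoms: iodine, II
Why: Appel-type (Garegg–Samuelsson) iodination proceeds by SN2 displacement at the primary carbon under near-neutral conditions, so neither ring stereocentre takes part.

Step 8
Reactants: 13 (2S,3S)-5-bromo-2-(3,4-dimethoxyphenyl)-3-(iodomethyl)-7-methoxy-2,3-dihydrobenzofuran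
Product: 14 (2S,3S)-5-bromo-2-(3,4-dimethoxyphenyl)-7-methoxy-3-methyl-2,3-dihydrobenzofuran
Conditions: NaBH4 (4 equiv), DMSO, rt to 50 °C
Reagents that add atoms: none
Why: SN2 hydride displacement of a primary alkyl iodide by NaBH4 in a dipolar aprotic solvent is a known dehalogenation that leaves aryl bromides alone and avoids radical conditions that could attack C–Br.

Step 9
Reactants: 15 ethyl (S)-lactate
Product: 16 ethyl (S)-2-[(tert-butyldiphenylsilyl)oxy]propanoate
Conditions: TBDPSCl, imidazole, DMF, rt
Reagents that add atoms: tert-butyl(chloro)diphenylsilane, CC(C)(C)[Si](Cl)(c1ccccc1)c1ccccc1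
Why: Imidazole-promoted O-silylation of a secondary alcohol does not touch the C–O stereocentre and installs a bulky, non-chelating group that fluoride can remove.

Step 10
Reactants: 16 ethyl (S)-2-[(tert-butyldiphenylsilyl)oxy]propanoate
Product: 17 (S)-2-[(tert-butyldiphenylsilyl)oxy]propanal
Conditions: i-Bu2AlH (1.1 equiv), CH2Cl2, −78 °C; aq potassium sodium tartrate; used at once
Reagents that add atoms: none
Why: Partial ester reduction with one equivalent of i-Bu2AlH at −78 °C stops at the aldehyde oxidation level until the quench, and immediate use of the aldehyde protects its α-stereocentre.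

Step 11
Reactants: 14 (2S,3S)-5-bromo-2-(3,4-dimethoxyphenyl)-7-methoxy-3-methyl-2,3-dihydrobenzofuran; 17 (S)-2-[(tert-butyldiphenylsilyl)oxy]propanal
Product: 19 (1R,2S)-2-[(tert-butyldiphenylsilyl)oxy]-1-[(2S,3S)-2-(3,4-dimethoxyphenyl)-7-methoxy-3-methyl-2,3-dihydrobenzofuran-5-yl]propan-1-ol, via C5 aryllithium 18 (not isolated)
Conditions: n-BuLi (1.05 equiv), THF, −78 °C; then 17 (1.3 equiv), −78 °C; sat. aq NH4Cl; chromatography to remove the minor C1' epimer
Reagents that add atoms: n-butyllithium, [Li]CCCC (lithium only in intermediate 18)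
Why: Bromine–lithium exchange followed by 1,2-addition under polar Felkin–Anh control, with the bulky non-chelating silyloxy group held anti to the incoming aryl nucleophile, should favour the 1,2-anti product and so set C1' as R next to the lactate-derived 2'S centre.

Step 12
Reactants: 19 (1R,2S)-2-[(tert-butyldiphenylsilyl)oxy]-1-[(2S,3S)-2-(3,4-dimethoxyphenyl)-7-methoxy-3-methyl-2,3-dihydrobenzofuran-5-yl]propan-1-ol
Product: 20 (1R,2S)-1-[(2S,3S)-2-(3,4-dimethoxyphenyl)-7-methoxy-3-methyl-2,3-dihydrobenzofuran-5-yl]propane-1,2-diol (target)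
Conditions: Bu4NF (1.5 equiv), THF, 0 °C to rt
Reagents that add atoms: none
Why: Fluoride desilylation is acid-free, which matters because the C1' benzylic alcohol para to O1 would ionise and epimerise under acidic deprotection.

**Compound list**
1 | 2-hydroxy-3-methoxyacetophenone | CC(=O)c1cccc(OC)c1O | starting material
2 | 1-(5-bromo-2-hydroxy-3-methoxyphenyl)ethan-1-one | CC(=O)c1cc(Br)cc(OC)c1O | intermediate
3 | N,N-dimethylformamide dimethyl acetal | COC(OC)N(C)C | starting material
4 | (E)-1-(5-bromo-2-hydroxy-3-methoxyphenyl)-3-(dimethylamino)prop-2-en-1-one | CN(C)/C=C/C(=O)c1cc(Br)cc(OC)c1O | intermediate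
5 | 6-bromo-8-methoxy-4H-chromen-4-one | COc1cc(Br)cc2c(=O)ccoc12 | intermediate
6 | 3,4-dimethoxyphenylboronic acid | COc1ccc(B(O)O)cc1OC | starting material
7 | (2S)-6-bromo-2-(3,4-dimethoxyphenyl)-8-methoxychroman-4-one | COc1ccc([C@@H]2CC(=O)c3cc(Br)cc(OC)c3O2)cc1OC | intermediate
8 | (2S)-6-bromo-2-(3,4-dimethoxyphenyl)-4,8-dimethoxy-2H-chromene | COc1ccc([C@H]2Oc3c(OC)cc(Br)cc3C(OC)=C2)cc1OC | intermediate (not isolated)
9 | acetoxy[(2R,3R)-6-bromo-2-(3,4-dimethoxyphenyl)-4,4,8-trimethoxychroman-3-yl](phenyl)-λ3-iodane, 2,3-trans | COc1ccc([C@H]2Oc3c(OC)cc(Br)cc3C(OC)(OC)[C@@H]2I(OC(C)=O)c4ccccc4)cc1OC | intermediate (not isolated)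
10 | [(2S,3S)-5-bromo-2-(3,4-dimethoxyphenyl)-7-methoxy-2,3-dihydrobenzofuran-3-yl]dimethoxycarbenium ion | COc1ccc([C@H]2Oc3c(OC)cc(Br)cc3[C@@H]2C(OC)=[O+]C)cc1OC | intermediate (not isolated)
11 | methyl (2S,3S)-trans-5-bromo-2-(3,4-dimethoxyphenyl)-7-methoxy-2,3-dihydrobenzofuran-3-carboxylate | COc1ccc([C@H]2Oc3c(OC)cc(Br)cc3[C@@H]2C(=O)OC)cc1OC | intermediate
12 | [(2S,3R)-5-bromo-2-(3,4-dimethoxyphenyl)-7-methoxy-2,3-dihydrobenzofuran-3-yl]methanol | COc1ccc([C@H]2Oc3c(OC)cc(Br)cc3[C@@H]2CO)cc1OC | intermediate
13 | (2S,3S)-5-bromo-2-(3,4-dimethoxyphenyl)-3-(iodomethyl)-7-methoxy-2,3-dihydrobenzofuran | COc1ccc([C@H]2Oc3c(OC)cc(Br)cc3[C@@H]2CI)cc1OC | intermediate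
14 | (2S,3S)-5-bromo-2-(3,4-dimethoxyphenyl)-7-methoxy-3-methyl-2,3-dihydrobenzofuran | COc1ccc([C@H]2Oc3c(OC)cc(Br)cc3[C@@H]2C)cc1OC | intermediate
15 | ethyl (S)-lactate | CCOC(=O)[C@H](C)O | starting material
16 | ethyl (S)-2-[(tert-butyldiphenylsilyl)oxy]propanoate | CCOC(=O)[C@H](C)O[Si](c1ccccc1)(c1ccccc1)C(C)(C)C | intermediate
17 | (S)-2-[(tert-butyldiphenylsilyl)oxy]propanal | O=C[C@H](C)O[Si](c1ccccc1)(c1ccccc1)C(C)(C)C | intermediate
18 | [(2S,3S)-2-(3,4-dimethoxyphenyl)-7-methoxy-3-methyl-2,3-dihydrobenzofuran-5-yl]lithium | COc1ccc([C@H]2Oc3c(OC)cc([Li])cc3[C@@H]2C)cc1OC | intermediate (not isolated)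
19 | (1R,2S)-2-[(tert-butyldiphenylsilyl)oxy]-1-[(2S,3S)-2-(3,4-dimethoxyphenyl)-7-methoxy-3-methyl-2,3-dihydrobenzofuran-5-yl]propan-1-ol | COc1ccc([C@H]2Oc3c(OC)cc([C@@H](O)[C@H](C)O[Si](c4ccccc4)(c4ccccc4)C(C)(C)C)cc3[C@@H]2C)cc1OC | intermediate
20 | (1R,2S)-1-[(2S,3S)-2-(3,4-dimethoxyphenyl)-7-methoxy-3-methyl-2,3-dihydrobenzofuran-5-yl]propane-1,2-diol | COc1ccc([C@H]2Oc3c(OC)cc([C@@H](O)[C@H](C)O)cc3[C@@H]2C)cc1OC | target

**Step count**
- Total steps: 12, of which 10 are in the main line and 2 make aldehyde 17.
- Longest linear sequence: 10 steps (steps 1–8, 11, 12).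

**Steps most likely to fail**

**Step 5 (key step).**
- What may go wrong: a competing 1,2-shift of the electron-rich C2 aryl group, or proton loss that aromatises the pyranone ring. The oxidant could attack ring C electrophilically. Ring A could migrate sluggishly because bromine sits meta to C4a. Acid-induced opening at C2–O1 could erode enantiopurity.
- Fallback: ring B is built by an intramolecular carbenoid C–H insertion instead of a contraction. It sets out from 2 and comes back at 11.
- O-Alkylation of 2 with 3,4-dimethoxybenzyl chloride (K2CO3, DMF) would give 1-[5-bromo-2-(3,4-dimethoxybenzyloxy)-3-methoxyphenyl]ethan-1-one F1.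
- Riley oxidation (SeO2, pyridine, 100 °C) would give the arylglyoxylic acid F2, and MeI/K2CO3 would give its methyl ester F3.
- Condensation with TsNHNH2 would give tosylhydrazone F4, and DBU in CH2Cl2 (Bamford–Stevens-type elimination) would give methyl aryldiazoacetate F5.
- Dirhodium tetrakis[N-phthaloyl-(R)-tert-leucinate], Rh2(R-PTTL)4, is the catalyst enantiomer expected to deliver 2S. In toluene at low temperature it should insert the carbenoid into the activated veratrylic C–H bond to give the cis ester F6.
- NaOMe in MeOH then epimerises C3 to the more stable trans ester 11.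

**Step 11.**
- What may go wrong: poor facial selectivity through partial chelation, enolisation or epimerisation of the aldehyde by the aryllithium, or protonation of the aryllithium.
- Fallback: C1' is set by chelation-controlled ketone reduction instead of by addition to the aldehyde. It sets out from 19 as obtained, since both C1' epimers converge, and comes back at 20.
- Dess–Martin periodinane would give the silyloxy ketone F10.
- Bu4NF buffered with AcOH would give the (S)-α-hydroxy ketone F11.
- Zn(BH4)2 in Et2O at −20 to 0 °C should tie the carbonyl and α-oxygen into a five-membered zinc chelate. Hydride then arrives on the face opposite the C2' methyl group and gives the anti diol 20 directly.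

**Step 4.**
- What may go wrong: protodeboronation of the electron-rich boronic acid, slow insertion into the 8-methoxy chromone, or insufficient enantioselectivity. The catalyst could also drift to zerovalent palladium and then insert into the C–Br bond.
- Fallback: the flavanone is made racemic by the chalcone route and then resolved. It sets out from 2 and comes back at 7.
- Claisen–Schmidt condensation of 2 with 3,4-dimethoxybenzaldehyde (KOH, EtOH) would give the 2'-hydroxychalcone F7.
- NaOAc in refluxing EtOH (intramolecular oxa-Michael addition) would give the racemic flavanone F8.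
- Kinetic resolution by asymmetric transfer hydrogenation uses RuCl(p-cymene)[(R,R)-TsDPEN] in HCO2H/Et3N. It should reduce the (R)-ketone faster to the (2R,4R)-cis-flavan-4-ol F9 and leave 7, which is separated by chromatography.

**Further compounds**
F1 | step 5 | 1-[5-bromo-2-(3,4-dimethoxybenzyloxy)-3-methoxyphenyl]ethan-1-one | CC(=O)c1cc(Br)cc(OC)c1OCc1ccc(OC)c(OC)c1
F2 | step 5 | 2-[5-bromo-2-(3,4-dimethoxybenzyloxy)-3-methoxyphenyl]-2-oxoacetic acid | OC(=O)C(=O)c1cc(Br)cc(OC)c1OCc1ccc(OC)c(OC)c1
F3 | step 5 | methyl 2-[5-bromo-2-(3,4-dimethoxybenzyloxy)-3-methoxyphenyl]-2-oxoacetate | COC(=O)C(=O)c1cc(Br)cc(OC)c1OCc1ccc(OC)c(OC)c1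
F4 | step 5 | methyl 2-[5-bromo-2-(3,4-dimethoxybenzyloxy)-3-methoxyphenyl]-2-(2-tosylhydrazinylidene)acetate | COC(=O)C(=NNS(=O)(=O)c1ccc(C)cc1)c1cc(Br)cc(OC)c1OCc1ccc(OC)c(OC)c1
F5 | step 5 | methyl 2-[5-bromo-2-(3,4-dimethoxybenzyloxy)-3-methoxyphenyl]-2-diazoacetate | COC(=O)C(=[N+]=[N-])c1cc(Br)cc(OC)c1OCc1ccc(OC)c(OC)c1
F6 | step 5 | methyl (2S,3R)-cis-5-bromo-2-(3,4-dimethoxyphenyl)-7-methoxy-2,3-dihydrobenzofuran-3-carboxylate | COc1ccc([C@H]2Oc3c(OC)cc(Br)cc3[C@H]2C(=O)OC)cc1OC
F7 | step 4 | (E)-1-(5-bromo-2-hydroxy-3-methoxyphenyl)-3-(3,4-dimethoxyphenyl)prop-2-en-1-one | COc1ccc(/C=C/C(=O)c2cc(Br)cc(OC)c2O)cc1OC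
F8 | step 4 | racemic 6-bromo-2-(3,4-dimethoxyphenyl)-8-methoxychroman-4-one | COc1ccc(C2CC(=O)c3cc(Br)cc(OC)c3O2)cc1OC
F9 | step 4 | (2R,4R)-cis-6-bromo-2-(3,4-dimethoxyphenyl)-8-methoxychroman-4-ol | COc1ccc([C@H]2C[C@@H](O)c3cc(Br)cc(OC)c3O2)cc1OC
F10 | step 11 | (S)-2-[(tert-butyldiphenylsilyl)oxy]-1-[(2S,3S)-2-(3,4-dimethoxyphenyl)-7-methoxy-3-methyl-2,3-dihydrobenzofuran-5-yl]propan-1-one | COc1ccc([C@H]2Oc3c(OC)cc(C(=O)[C@H](C)O[Si](c4ccccc4)(c4ccccc4)C(C)(C)C)cc3[C@@H]2C)cc1OC
F11 | step 11 | (S)-2-hydroxy-1-[(2S,3S)-2-(3,4-dimethoxyphenyl)-7-methoxy-3-methyl-2,3-dihydrobenzofuran-5-yl]propan-1-one | COc1ccc([C@H]2Oc3c(OC)cc(C(=O)[C@H](C)O)cc3[C@@H]2C)cc1OC
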